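The route rests on unit A, the chlorine-free chromone: its C4 carbonyl is flanked by the benzylic carbon C3 and by the ring-A carbon C4a, so both C–C bonds to C4 are disconnected. A palladium-catalysed carbonylative Suzuki coupling joins a benzylic bromide, carbon monoxide and 2,4-dimethoxyphenylboronic acid, forming C3–C4 and C4–C4a in one operation and fixing the ring-A oxygens through the boron position. The bromide partner is the complete, O-methylated chlorinated half: an 8-chloro-7-methoxyisoflavone whose 4'-oxygen carries a 2-methoxy-5-(bromomethyl)phenyl ring. Global demethylation and a one-carbon O1–C2–C3 closure then complete unit A.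

Key step: step 6

Remark: the target contains no stereogenic element, so no step has to control configuration.
Remark: the diaryl ether is built from a 4'-bromo isoflavone and isovanillin, so that 7-OH is the only free phenol when the methyl ether is installed and no selective mono-methylation is needed.

Step 1
Reactants: 1 2-chlororesorcinol; 2 4-bromophenylacetic acid
Product: 4 3-(4-bromophenyl)-8-chloro-7-hydroxychromen-4-one, via bromo-deoxybenzoin 3 (not isolated)
Conditions: BF3·OEt2 (as solvent), 85 °C; then DMF, MsCl, 50 → 80 °C; H2O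
Reagents that add atoms: N,N-dimethylformamide, CN(C)C=O
Why: BF3-promoted Friedel–Crafts acylation can only occur at the equivalent C4/C6 positions of symmetric 2-chlororesorcinol, and the resulting 2-hydroxydeoxybenzoin is formylated at its methylene by the DMF–MsCl Vilsmeier-type reagent and closes through the chelated ortho hydroxyl to the pyranone (one-pot deoxybenzoin isoflavone synthesis).

Step 2
Reactants: 4 3-(4-bromophenyl)-8-chloro-7-hydroxychromen-4-one
Product: 5 3-(4-bromophenyl)-8-chloro-7-methoxychromen-4-one
Conditions: MeI, K2CO3, DMF, rt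
Reagents that add atoms: iodomethane, CI
Why: Williamson ether synthesis on the single, acidic 7-OH; the pyranone tolerates carbonate in DMF at room temperature.

Step 3
Reactants: 5 3-(4-bromophenyl)-8-chloro-7-methoxychromen-4-one; 6 isovanillin (3-hydroxy-4-methoxybenzaldehyde)
Product: 7 3-[4-(8-chloro-7-methoxy-4-oxochromen-3-yl)phenoxy]-4-methoxybenzaldehyde
Conditions: CuI (cat.), N,N-dimethylglycine·HCl (cat.), Cs2CO3, dioxane, 90 °C, N2
Reagents that add atoms: none
Why: Copper-catalysed Ullmann diaryl ether synthesis between the unhindered aryl bromide and the phenoxide of isovanillin; the non-enolisable aldehyde and the hindered C8–Cl bond are inert to Cu(I)/amino acid catalysis at this temperature, and no hydroxide or alkoxide is present to open the pyranone.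

Step 4
Reactants: 7 3-[4-(8-chloro-7-methoxy-4-oxochromen-3-yl)phenoxy]-4-methoxybenzaldehyde
Product: 8 8-chloro-3-[4-[5-(hydroxymethyl)-2-methoxyphenoxy]phenyl]-7-methoxychromen-4-one
Conditions: NaBH4, THF/MeOH, 0 °C
Reagents that add atoms: none
Why: Borohydride reduction of the aryl aldehyde, which is far more electrophilic than the vinylogous ester carbonyl of the chromone, so a small excess of hydride at 0 °C should leave the pyranone untouched.

Step 5
Reactants: 8 8-chloro-3-[4-[5-(hydroxymethyl)-2-methoxyphenoxy]phenyl]-7-methoxychromen-4-one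
Product: 9 3-[4-[5-(bromomethyl)-2-methoxyphenoxy]phenyl]-8-chloro-7-methoxychromen-4-one
Conditions: PBr3, CH2Cl2, 0 °C; cold NaHCO3 wash, used crude
Reagents that add atoms: phosphorus tribromide, BrP(Br)Br
Why: PBr3 bromination of an electron-rich benzylic alcohol through its phosphite ester; aryl ethers, the aryl chloride and the chromone are inert, and the labile p-methoxybenzyl-type bromide is carried on without storage.

Step 6
Reactants: 9 3-[4-[5-(bromomethyl)-2-methoxyphenoxy]phenyl]-8-chloro-7-methoxychromen-4-one; 10 2,4-dimethoxyphenylboronic acid; 11 carbon monoxide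
Product: 12 8-chloro-3-[4-[5-[2-(2,4-dimethoxyphenyl)-2-oxoethyl]-2-methoxyphenoxy]phenyl]-7-methoxychromen-4-one
Conditions: PdCl2(PPh3)2 (cat.), K2CO3, CO (5 bar), anisole, 80 °C
Reagents that add atoms: none
Why: Pd(0) adds oxidatively to the benzylic C–Br bond of 9; the benzylpalladium bromide has no β-hydrogen and inserts CO quickly to an arylacetyl–Pd species, which takes the aryl group from the boronate of 10 and reductively eliminates ketone 12. The closest known reaction type is the carbonylative Suzuki–Miyaura coupling of benzyl halides with arylboronic acids to 1,2-diarylethanones. No ring is closed and no stereocentre is created. The step needs carbonylative over direct benzyl–aryl coupling and benzylic C–Br over aryl C–Cl reactivity: CO pressure and the fast migratory insertion at a benzyl–Pd centre should secure the first, and a PPh3-ligated catalyst at 80 °C, which does not insert into the electron-rich C8–Cl bond flanked by O1 and 7-OMe, should secure the second. The acyl carbon ends on the carbon that carried boron, so the 2,4-dioxygenation of ring A is fixed by the choice of 10. Carbonate base in a non-hydroxylic solvent spares the pyranone of unit B and limits solvolysis of the bromide.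

Step 7
Reactants: 12 8-chloro-3-[4-[5-[2-(2,4-dimethoxyphenyl)-2-oxoethyl]-2-methoxyphenoxy]phenyl]-7-methoxychromen-4-one
Product: 13 8-chloro-3-[4-[5-[2-(2,4-dihydroxyphenyl)-2-oxoethyl]-2-hydroxyphenoxy]phenyl]-7-hydroxychromen-4-one
Conditions: BBr3 (excess), CH2Cl2, −78 °C → rt; then MeOH, H2O
Reagents that add atoms: none
Why: BBr3 ether cleavage, in which bromide attacks the methyl carbon of each O–B-complexed aryl methyl ether, whereas the diaryl ether (no SN2-capable carbon), the aryl chloride, the ketone and the pyranone persist, and the benzyl ring has no ortho oxygen that could close a benzofuran onto the ketone.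

Step 8
Reactants: 13 8-chloro-3-[4-[5-[2-(2,4-dihydroxyphenyl)-2-oxoethyl]-2-hydroxyphenoxy]phenyl]-7-hydroxychromen-4-one
Product: 14 Bisoflavolin K, 8-chloro-7-hydroxy-3-[4-[2-hydroxy-5-(7-hydroxy-4-oxochromen-3-yl)phenoxy]phenyl]chromen-4-one
Conditions: BF3·OEt2 (as solvent), DMF, MsCl, 50 → 80 °C; H2O
Reagents that add atoms: N,N-dimethylformamide, CN(C)C=O
Why: Deoxybenzoin-to-isoflavone closure, in which the DMF–MsCl Vilsmeier-type reagent formylates the activated methylene and the ortho hydroxyl adds to the iminium carbon and expels dimethylamine, forming C2–C3 and O1–C2 of unit A; the remaining phenols are tolerated in this protocol because they are tied up as BF3 complexes.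

Compound list
1 | 2-chlororesorcinol | Oc1cccc(O)c1Cl | starting material
2 | 4-bromophenylacetic acid | OC(=O)Cc1ccc(Br)cc1 | starting material
3 | 2-(4-bromophenyl)-1-(3-chloro-2,4-dihydroxyphenyl)ethanone | O=C(Cc1ccc(Br)cc1)c1ccc(O)c(Cl)c1O | intermediate
4 | 3-(4-bromophenyl)-8-chloro-7-hydroxychromen-4-one | O=c1c(-c2ccc(Br)cc2)coc2c(Cl)c(O)ccc12 | intermediate
5 | 3-(4-bromophenyl)-8-chloro-7-methoxychromen-4-one | O=c1c(-c2ccc(Br)cc2)coc2c(Cl)c(OC)ccc12 | intermediate
6 | isovanillin (3-hydroxy-4-methoxybenzaldehyde) | COc1ccc(C=O)cc1O | starting material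
7 | 3-[4-(8-chloro-7-methoxy-4-oxochromen-3-yl)phenoxy]-4-methoxybenzaldehyde | COc1ccc(C=O)cc1Oc1ccc(-c2coc3c(Cl)c(OC)ccc3c2=O)cc1 | intermediate
8 | 8-chloro-3-[4-[5-(hydroxymethyl)-2-methoxyphenoxy]phenyl]-7-methoxychromen-4-one | COc1ccc(CO)cc1Oc1ccc(-c2coc3c(Cl)c(OC)ccc3c2=O)cc1 | intermediate
9 | 3-[4-[5-(bromomethyl)-2-methoxyphenoxy]phenyl]-8-chloro-7-methoxychromen-4-one | BrCc1ccc(OC)c(Oc2ccc(-c3coc4c(Cl)c(OC)ccc4c3=O)cc2)c1 | intermediate
10 | 2,4-dimethoxyphenylboronic acid | COc1ccc(B(O)O)c(OC)c1 | starting material
11 | carbon monoxide | [C-]#[O+] | starting material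
12 | 8-chloro-3-[4-[5-[2-(2,4-dimethoxyphenyl)-2-oxoethyl]-2-methoxyphenoxy]phenyl]-7-methoxychromen-4-one | COc1ccc(C(=O)Cc2ccc(OC)c(Oc3ccc(-c4coc5c(Cl)c(OC)ccc5c4=O)cc3)c2)c(OC)c1 | intermediate
13 | 8-chloro-3-[4-[5-[2-(2,4-dihydroxyphenyl)-2-oxoethyl]-2-hydroxyphenoxy]phenyl]-7-hydroxychromen-4-one | Oc1ccc(C(=O)Cc2ccc(O)c(Oc3ccc(-c4coc5c(Cl)c(O)ccc5c4=O)cc3)c2)c(O)c1 | intermediate
14 | Bisoflavolin K, 8-chloro-7-hydroxy-3-[4-[2-hydroxy-5-(7-hydroxy-4-oxochromen-3-yl)phenoxy]phenyl]chromen-4-one (achiral) | O=c1c(-c2ccc(O)c(Oc3ccc(-c4coc5c(Cl)c(O)ccc5c4=O)cc3)c2)coc2cc(O)ccc12 | target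

Total step count: 8
Longest linear sequence: 8 steps (1 and 2 to 14); 6, 10 and 11 enter as purchased materials.

Steps most likely to fail

Step 6. Direct benzyl–aryl coupling without CO uptake, protodeboronation of the electron-rich ortho-methoxy boronic acid, or homocoupling and solvolysis of the benzylic bromide may outrun the carbonylative pathway. The fallback sets out from 9 and returns at 12 without CO or boron. Zinc dust (LiCl, THF, 0 °C) inserts into the benzylic C–Br bond to give [3-[4-(8-chloro-7-methoxy-4-oxochromen-3-yl)phenoxy]-4-methoxyphenyl]methylzinc bromide F1. This is acylated with purchased 2,4-dimethoxybenzoyl chloride under Pd(PPh3)4 catalysis (Negishi acylation) to give 12. The organozinc is too weak a nucleophile to attack the chromone, and the C8–Cl bond is not touched by the PPh3 catalyst.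

Step 3. O-arylation by the ortho-substituted, aldehyde-deactivated phenoxide may be slow, so that prolonged heating with carbonate leads to opening of the pyranone or to hydrodebromination. The fallback sets out from 5 and returns at 7 by an oxidative copper coupling at low temperature. Miyaura borylation (B2pin2, PdCl2(dppf), KOAc, dioxane, 80 °C) converts the C–Br bond into 8-chloro-7-methoxy-3-[4-(4,4,5,5-tetramethyl-1,3,2-dioxaborolan-2-yl)phenyl]chromen-4-one F2. Chan–Lam coupling of F2 with isovanillin 6 (Cu(OAc)2, B(OH)3, pyridine, 4 Å MS, MeCN, air) then gives 7.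

Step 7. Cleavage of four ethers at once may stop at partly methylated phenols, notably at the chlorine-flanked 7-OMe. Forcing it may degrade the enolisable ketone, and the polar tetraphenol may be lost on isolation. The fallback sets out from 12 and returns at 14 by closing ring C of unit A before the full deprotection.
- BCl3 (CH2Cl2, −78 → 0 °C) removes only the methyl ether ortho to the ketone through a boron chelate and gives 8-chloro-3-[4-[5-[2-(2-hydroxy-4-methoxyphenyl)-2-oxoethyl]-2-methoxyphenoxy]phenyl]-7-methoxychromen-4-one F3.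
- DMF dimethyl acetal (toluene, 100 °C) forms the enaminone, which cyclises to 8-chloro-7-methoxy-3-[4-[2-methoxy-5-(7-methoxy-4-oxochromen-3-yl)phenoxy]phenyl]chromen-4-one F4.
- F4 has no enolisable ketone and can be demethylated under forcing conditions (BBr3, CH2Cl2, rt to reflux) to give 14.

Further compounds
F1 | step 6 | [3-[4-(8-chloro-7-methoxy-4-oxochromen-3-yl)phenoxy]-4-methoxyphenyl]methylzinc bromide | Br[Zn]Cc1ccc(OC)c(Oc2ccc(-c3coc4c(Cl)c(OC)ccc4c3=O)cc2)c1
F2 | step 3 | 8-chloro-7-methoxy-3-[4-(4,4,5,5-tetramethyl-1,3,2-dioxaborolan-2-yl)phenyl]chromen-4-one | CC1(C)OB(c2ccc(-c3coc4c(Cl)c(OC)ccc4c3=O)cc2)OC1(C)C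
F3 | step 7 | 8-chloro-3-[4-[5-[2-(2-hydroxy-4-methoxyphenyl)-2-oxoethyl]-2-methoxyphenoxy]phenyl]-7-methoxychromen-4-one | COc1ccc(C(=O)Cc2ccc(OC)c(Oc3ccc(-c4coc5c(Cl)c(OC)ccc5c4=O)cc3)c2)c(O)c1
F4 | step 7 | 8-chloro-7-methoxy-3-[4-[2-methoxy-5-(7-methoxy-4-oxochromen-3-yl)phenoxy]phenyl]chromen-4-one | COc1ccc2c(=O)c(-c3ccc(OC)c(Oc4ccc(-c5coc6c(Cl)c(OC)ccc6c5=O)cc4)c3)coc2c1
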